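Start from the easy end of the flask followed so far, the grey run.

| setting | grey | flask |
|---|---|---|
| starting material | 0.010 M | 0.010 M |
| reagent | 4 equiv | 4.00 equiv |
| remark | the very flask that is asked about, followed so far |  |
| time |  | 30 h |
grey run (percent of the starting material charged)

| time / h | target / % |
|---|---|
| 0.417 | 29.3 |
| 1.33 | 14.6 |
| 2.50 | 3.2 |
| 4.00 | 0 |

(standard deviation of a reading: 0.5 percentage points)
- the analysis behind the earlier runs scatters by 0.5 percentage points, standard deviation
- the moment within 30 h at which there is most target
- the amount of target, in percent of the starting material charged, at that time
- earliest time at which at least nineteen twentieths of that best amount are there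
- latest time at which they still are

In its tail the target falls steadily, so the readings 14.6% at 1.33 h and 3.2% at 2.50 h give a decay constant of 1.30 /h. Suppose that this loss is target reacting further with reagent, pseudo-first-order in target while c(reagent) stands in excess. Treat the reagent spent as a correction to the charge: subtract one equivalent for the starting material and 0.5 for target already over-reacted, which leaves c(reagent) near 0.0250 M in the tail. Dividing gives the wear constant 51.9 /M/h, the target's loss rate constant per unit of c(reagent), as a reading.

Near the top, subtract one equivalent only, so c(reagent) is near 0.0300 M. Take the peak at one lifetime of target, 1/(wear constant × c(reagent)), which is 0.642 h. That is later than the first sample, so the top should stand above 29.3%.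

The forecast, holding that “the two steps have comparable rates”, gave 30.5% at 0.53 h, earlier than my time, and a window from 0.37 h to 0.72 h.

The flask gives 31.3% at 0.551 h, which is 0.0910 h before my time, and a window from 0.424 h to 0.707 h.

    intermediate → side product (k = 0.0280 /min)
    target → over-reaction product B (k = 2.30 × 10⁻⁵ /min)
    reagent + target → over-reaction product A (k = 0.990 /M/min)
    starting material + reagent → intermediate + by-product (k = 2.70 /M/min)
    intermediate → target (k = 0.0530 /min)

Carry the wear constant to the end of this flask. There the reagent stands at 58.7% of its charge, or 0.0235 M, so at that c(reagent) the target's half-life by over-reaction is 0.569 h, shorter than the 30 h allowed, and the target reads 0%. In the neighbour flask with 1.60 equiv of reagent, the reagent at 30.0 h stands at 1.94% of its charge, or 3.10 × 10⁻⁴ M. The same reckoning at that final c(reagent) gives a half-life of 43.1 h, longer than the time allowed, and that flask holds 7.78% of target at 30.0 h.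

The numbers in the tables were generated by integration with constants of no real substance.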